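**Remark:** flavan numbering is used for the target (O1, C2, C3, C4, C4a, C5–C8, C8a; rings A, B and C); the acetylated phloroglucinol ring is called ring D.
**Assumption:** the absolute sense of induction by the chiral acid in step 9 cannot be predicted with certainty; it is to be established on the first run.

## Retrosynthetic overview

1. The target comes from its tetra-O-benzyl ether by hydrogenolysis; the C3 hydroxyl is carried through the key step as a C3–B bond and revealed by stereoretentive oxidation.
2. Key disconnection: ring C is opened across C4–C3 and O1–C2 to the ortho-quinone methide of ring A (oxadiene O1=C8a–C4a=C4) and an E-styrylboronate (C2=C3, ring B on C2, boron on C3).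
3. Enabling feature: O1 and the C4 methylene are ortho substituents of the phloroglucinol ring A (a latent oxadiene), C2 carries the electron-rich catechol ring B, and the 2,3-trans relation maps onto the E-alkene.
4. The methide precursor arises from 3,5-bis(benzyloxy)phenol by two boron-templated ortho-hydroxymethylations through temporary dioxaborin rings. The first arm is spent in a Friedel–Crafts union with ring D, the second becomes C4, and the single free phenol between both arms becomes O1, which fixes ring D at C8 and not C6.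
5. Rings A, B and D are bought as benzenes (ring D is adjusted in four steps from 2-methylphloroglucinol); ring C is the only ring formed, in step 9.

Key step: step 9

## Route

Step 1
Reactants: 1 2-methylbenzene-1,3,5-triol
Product: 2 1-(2,4,6-trihydroxy-3-methylphenyl)ethan-1-one
Conditions: AcCl (1.1 equiv), AlCl3 (3.5 equiv), PhNO2–CH2Cl2, 0 to 50 °C; aq. HCl
Reagents that add atoms: acetyl chloride, CC(Cl)=O
Why: Friedel–Crafts C-acylation of the phloroglucinol, whose two free ring carbons are equivalent and whose first acyl group deactivates the ring against a second acylation.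

Step 2
Reactants: 2 1-(2,4,6-trihydroxy-3-methylphenyl)ethan-1-one
Product: 3 1-[4,6-bis(benzyloxy)-2-hydroxy-3-methylphenyl]ethan-1-one
Conditions: BnBr (2.1 equiv), K2CO3 (2.2 equiv), DMF, rt to 40 °C
Reagents that add atoms: benzyl bromide, BrCc1ccccc1
Why: Williamson etherification under weak base, in which the 4-OH para to the acetyl group is the most acidic and, of the two chelating ortho hydroxyls, the one flanked by the C-methyl group is the more hindered and stays hydrogen-bonded to the carbonyl, so the 4,6-dibenzyl ether should dominate.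

Step 3
Reactants: 3 1-[4,6-bis(benzyloxy)-2-hydroxy-3-methylphenyl]ethan-1-one
Product: 4 1-[4,6-bis(benzyloxy)-2-methoxy-3-methylphenyl]ethan-1-one
Conditions: MeI (3 equiv), K2CO3 (3 equiv), DMF, 50 °C
Reagents that add atoms: iodomethane, CI
Why: Williamson O-methylation of the remaining chelated, hindered phenol under more forcing conditions places the methoxy group between acetyl and methyl.

Step 4
Reactants: 4 1-[4,6-bis(benzyloxy)-2-methoxy-3-methylphenyl]ethan-1-one
Product: 5 1-(4,6-dihydroxy-2-methoxy-3-methylphenyl)ethan-1-one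
Conditions: H2 (1 atm), 10% Pd/C, EtOAc–MeOH, rt
Reagents that add atoms: none
Why: Hydrogenolysis of the two aryl benzyl ethers over palladium, which should not reduce the twisted, di-ortho-substituted aryl ketone at atmospheric pressure.

Step 5
Reactants: 6 3,5-bis(benzyloxy)phenol
Product: 8 3,5-bis(benzyloxy)-2-(hydroxymethyl)phenol, via dioxaborin 7 (not isolated)
Conditions: PhB(OH)2 (1.2 equiv), (CH2O)n (2 equiv), EtCO2H (cat.), toluene, reflux, Dean–Stark; then diethanolamine (1.5 equiv), THF–Et2O, rt
Reagents that add atoms: formaldehyde (from paraformaldehyde), C=O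
Why: Boronic acid-templated ortho-hydroxymethylation, in which the aryl phenylboronate delivers formaldehyde through a six-membered transition state to the ortho carbon only and closes the temporary dioxaborin ring of 7, which also blocks a second hydroxymethylation; transesterification with diethanolamine then frees 8.

Step 6
Reactants: 8 3,5-bis(benzyloxy)-2-(hydroxymethyl)phenol; 5 1-(4,6-dihydroxy-2-methoxy-3-methylphenyl)ethan-1-one
Product: 10 1-{3-[2,4-bis(benzyloxy)-6-hydroxybenzyl]-2,4-dihydroxy-6-methoxy-5-methylphenyl}ethan-1-one, via ortho-quinone methide 9 (not isolated)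
Conditions: 5 (3 equiv), pyridinium p-toluenesulfonate (5 mol %), 1,4-dioxane, 60 °C, 8 added over 4 h
Reagents that add atoms: none
Why: Acid-catalysed dehydration of the ortho-hydroxybenzyl alcohol gives ortho-quinone methide 9, which is captured in a Friedel–Crafts C-alkylation by the only unsubstituted ring carbon of 5, while the excess of 5 and the slow addition of 8 hold back self-condensation of 9 with ring A.

Step 7
Reactants: 10 1-{3-[2,4-bis(benzyloxy)-6-hydroxybenzyl]-2,4-dihydroxy-6-methoxy-5-methylphenyl}ethan-1-one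
Product: 12 1-{3-[4,6-bis(benzyloxy)-2-hydroxy-3-(hydroxymethyl)benzyl]-2,4-dihydroxy-6-methoxy-5-methylphenyl}ethan-1-one, via dioxaborin 11 (not isolated)
Conditions: PhB(OH)2 (2.5 equiv), (CH2O)n (3 equiv), EtCO2H (cat.), toluene, 90 °C, 4 Å MS; then diethanolamine (4 equiv), THF, rt, pH 7 buffer wash; used crude
Reagents that add atoms: formaldehyde (from paraformaldehyde), C=O
Why: Second boronic acid-templated ortho-hydroxymethylation, for which ring A of 10 offers one free phenol with one free ortho carbon (the future C4a) while both phenols of ring D have substituted ortho carbons, so formaldehyde can be delivered only there and not to C6, which the template cannot reach.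

Step 8
Reactants: 13 3,4-bis(benzyloxy)benzaldehyde
Product: 14 2-{(E)-2-[3,4-bis(benzyloxy)phenyl]ethenyl}-4,4,5,5-tetramethyl-1,3,2-dioxaborolane
Conditions: CH2(Bpin)2 (1.2 equiv), LiTMP (lithium 2,2,6,6-tetramethylpiperidide, 1.2 equiv), THF, 0 °C; then 13, −78 °C to rt; aq. NH4Cl
Reagents that add atoms: bis(4,4,5,5-tetramethyl-1,3,2-dioxaborolan-2-yl)methane, CC1(C)OB(CB2OC(C)(C)C(C)(C)O2)OC1(C)C
Why: Boron–Wittig olefination, in which the α-boryl carbanion adds to the aldehyde and syn-elimination of the boron–oxygen pair gives the E-alkenylboronate.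

Step 9
Reactants: 12 1-{3-[4,6-bis(benzyloxy)-2-hydroxy-3-(hydroxymethyl)benzyl]-2,4-dihydroxy-6-methoxy-5-methylphenyl}ethan-1-one; 14 2-{(E)-2-[3,4-bis(benzyloxy)phenyl]ethenyl}-4,4,5,5-tetramethyl-1,3,2-dioxaborolane
Product: 16 1-(3-{[(2S,3S)-5,7-bis(benzyloxy)-2-[3,4-bis(benzyloxy)phenyl]-3-(4,4,5,5-tetramethyl-1,3,2-dioxaborolan-2-yl)-3,4-dihydro-2H-chromen-8-yl]methyl}-2,4-dihydroxy-6-methoxy-5-methylphenyl)ethan-1-one, via ortho-quinone methide 15 (not isolated)
Conditions: 14 (2 equiv), 3,3'-bis(2,4,6-triisopropylphenyl)-1,1'-binaphthyl-2,2'-diyl N-(trifluoromethanesulfonyl)phosphoramide (10 mol %, the enantiomer that delivers 16), 5 Å MS, CH2Cl2, −20 to 0 °C, 12 added over 6 h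
Reagents that add atoms: none
Why: Proposed new method: the chiral acid ionises the benzylic alcohol of 12 to the ion-paired, hydrogen-bonded ortho-quinone methide 15 (oxadiene O1=C8a–C4a=C4), which combines with the E-styrylboronate 14 in an inverse-electron-demand oxa-[4+2] cycloaddition (hetero-Diels–Alder reaction) that is concerted but asynchronous, the C4–C3 bond leading and the O1–C2 bond following as positive charge builds at the benzylic C2. The closest known reactions are the chiral Brønsted acid-catalysed [4+2] cycloadditions of ortho-quinone methides from ortho-hydroxybenzyl alcohols with styrenes and the thermal cycloadditions of ortho-quinone methides with E-configured β-substituted styrenes to trans-2-aryl-3-substituted chromans; a β-boryl styrene, an unsubstituted methide carbon and a polyphenolic substrate have not been combined with such a catalyst. Ring C is the only ring closed, as a six-membered pyran by [4+2] cycloaddition (in the stepwise limit a 6-endo capture of the C2 benzylic cation by O1). C2 and C3 are set together: their trans relation follows from suprafacial addition to the E-alkene (and is also the diequatorial outcome of a stepwise closure), and their absolute configuration from the chiral phosphoramide anion that is bound to the O1–H of the methide and shields one face of the approaching alkene, C4 being non-stereogenic so that no endo/exo question arises. The step needs regioselectivity, site selectivity and chemoselectivity: boron instead of oxygen on C3 leaves the electron-rich ring B as the only polarising group, so the larger HOMO coefficient sits on the boron-bearing carbon and the charge at C2 is benzylic and β to the C–B bond; ring A carries only one free phenol, flanked by C4 and by the CH2 bridge, so only O1 can enter the pyran ring and ring D is fixed at C8; the pinacol ester on boron resists alkenyl transfer and protodeboronation.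

Step 10
Reactants: 16 1-(3-{[(2S,3S)-5,7-bis(benzyloxy)-2-[3,4-bis(benzyloxy)phenyl]-3-(4,4,5,5-tetramethyl-1,3,2-dioxaborolan-2-yl)-3,4-dihydro-2H-chromen-8-yl]methyl}-2,4-dihydroxy-6-methoxy-5-methylphenyl)ethan-1-one
Product: 18 1-(3-{[(2R,3S)-5,7-bis(benzyloxy)-2-[3,4-bis(benzyloxy)phenyl]-3-hydroxy-3,4-dihydro-2H-chromen-8-yl]methyl}-2,4-dihydroxy-6-methoxy-5-methylphenyl)ethan-1-one, via borate ester 17 (not isolated)
Conditions: NaBO3·4H2O (3 equiv), THF–H2O (1:1), 0 °C to rt
Reagents that add atoms: sodium perborate tetrahydrate (dimeric peroxoborate), [Na+].[Na+].O[B-]1(O)OO[B-](O)(O)OO1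
Why: Oxidation of the secondary alkylboronate by peroxoborate through 1,2-migration of C3 from boron to oxygen with retention of configuration, followed by hydrolysis of borate 17, gives the 2,3-trans alcohol (the descriptor at C2 changes from S to R only because oxygen replaces boron in the priority order), and the mildly basic perborate should spare the chelated aryl ketone from Dakin or Baeyer–Villiger oxidation.

Step 11
Reactants: 18 1-(3-{[(2R,3S)-5,7-bis(benzyloxy)-2-[3,4-bis(benzyloxy)phenyl]-3-hydroxy-3,4-dihydro-2H-chromen-8-yl]methyl}-2,4-dihydroxy-6-methoxy-5-methylphenyl)ethan-1-one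
Product: 19 pilosanol N
Conditions: H2 (1 atm), 20% Pd(OH)2/C, THF–MeOH, rt
Reagents that add atoms: none
Why: Hydrogenolysis of the four aryl benzyl ethers under neutral conditions, which should leave the benzylic C2–O1 bond of the flavan, the diarylmethane bridge and the chelated ketone intact and avoids base-induced epimerisation at C2.

## Compound list

1 | 2-methylbenzene-1,3,5-triol (2-methylphloroglucinol) | Cc1c(O)cc(O)cc1O | starting material
2 | 1-(2,4,6-trihydroxy-3-methylphenyl)ethan-1-one | CC(=O)c1c(O)cc(O)c(C)c1O | intermediate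
3 | 1-[4,6-bis(benzyloxy)-2-hydroxy-3-methylphenyl]ethan-1-one | CC(=O)c1c(O)c(C)c(OCc2ccccc2)cc1OCc1ccccc1 | intermediate
4 | 1-[4,6-bis(benzyloxy)-2-methoxy-3-methylphenyl]ethan-1-one | CC(=O)c1c(OC)c(C)c(OCc2ccccc2)cc1OCc1ccccc1 | intermediate
5 | 1-(4,6-dihydroxy-2-methoxy-3-methylphenyl)ethan-1-one (ring D) | CC(=O)c1c(OC)c(C)c(O)cc1O | intermediate
6 | 3,5-bis(benzyloxy)phenol (ring A) | Oc1cc(OCc2ccccc2)cc(OCc2ccccc2)c1 | starting material
7 | 5,7-bis(benzyloxy)-2-phenyl-4H-1,3,2-benzodioxaborinine | c1ccc(cc1)B1OCc2c(OCc3ccccc3)cc(OCc3ccccc3)cc2O1 | intermediate (not isolated)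
8 | 3,5-bis(benzyloxy)-2-(hydroxymethyl)phenol | OCc1c(O)cc(OCc2ccccc2)cc1OCc1ccccc1 | intermediate
9 | 3,5-bis(benzyloxy)-6-methylidenecyclohexa-2,4-dien-1-one (ortho-quinone methide) | C=C1C(=O)C=C(OCc2ccccc2)C=C1OCc1ccccc1 | intermediate (not isolated)
10 | 1-{3-[2,4-bis(benzyloxy)-6-hydroxybenzyl]-2,4-dihydroxy-6-methoxy-5-methylphenyl}ethan-1-one | CC(=O)c1c(O)c(Cc2c(O)cc(OCc3ccccc3)cc2OCc2ccccc2)c(O)c(C)c1OC | intermediate
11 | 1-(3-{[5,7-bis(benzyloxy)-2-phenyl-4H-1,3,2-benzodioxaborinin-8-yl]methyl}-2,4-dihydroxy-6-methoxy-5-methylphenyl)ethan-1-one | CC(=O)c1c(O)c(Cc2c(OCc3ccccc3)cc(OCc3ccccc3)c3COB(c4ccccc4)Oc23)c(O)c(C)c1OC | intermediate (not isolated)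
12 | 1-{3-[4,6-bis(benzyloxy)-2-hydroxy-3-(hydroxymethyl)benzyl]-2,4-dihydroxy-6-methoxy-5-methylphenyl}ethan-1-one | CC(=O)c1c(O)c(Cc2c(O)c(CO)c(OCc3ccccc3)cc2OCc2ccccc2)c(O)c(C)c1OC | intermediate
13 | 3,4-bis(benzyloxy)benzaldehyde (ring B) | O=Cc1ccc(OCc2ccccc2)c(OCc2ccccc2)c1 | starting material
14 | 2-{(E)-2-[3,4-bis(benzyloxy)phenyl]ethenyl}-4,4,5,5-tetramethyl-1,3,2-dioxaborolane | CC1(C)OB(/C=C/c2ccc(OCc3ccccc3)c(OCc3ccccc3)c2)OC1(C)C | intermediate
15 | 2-[(3-acetyl-2,6-dihydroxy-4-methoxy-5-methylphenyl)methyl]-3,5-bis(benzyloxy)-6-methylidenecyclohexa-2,4-dien-1-one (ortho-quinone methide) | CC(=O)c1c(O)c(CC2=C(OCc3ccccc3)C=C(OCc3ccccc3)C(=C)C2=O)c(O)c(C)c1OC | intermediate (not isolated)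
16 | 1-(3-{[(2S,3S)-5,7-bis(benzyloxy)-2-[3,4-bis(benzyloxy)phenyl]-3-(4,4,5,5-tetramethyl-1,3,2-dioxaborolan-2-yl)-3,4-dihydro-2H-chromen-8-yl]methyl}-2,4-dihydroxy-6-methoxy-5-methylphenyl)ethan-1-one (2,3-trans) | COc1c(C)c(O)c(Cc2c(OCc3ccccc3)cc(OCc3ccccc3)c3c2O[C@H](c2ccc(OCc4ccccc4)c(OCc4ccccc4)c2)[C@@H](B2OC(C)(C)C(C)(C)O2)C3)c(O)c1C(C)=O | intermediate
17 | 1-(3-{[(2R,3S)-5,7-bis(benzyloxy)-2-[3,4-bis(benzyloxy)phenyl]-3-[(4,4,5,5-tetramethyl-1,3,2-dioxaborolan-2-yl)oxy]-3,4-dihydro-2H-chromen-8-yl]methyl}-2,4-dihydroxy-6-methoxy-5-methylphenyl)ethan-1-one (borate ester) | COc1c(C)c(O)c(Cc2c(OCc3ccccc3)cc(OCc3ccccc3)c3c2O[C@H](c2ccc(OCc4ccccc4)c(OCc4ccccc4)c2)[C@@H](OB2OC(C)(C)C(C)(C)O2)C3)c(O)c1C(C)=O | intermediate (not isolated)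
18 | 1-(3-{[(2R,3S)-5,7-bis(benzyloxy)-2-[3,4-bis(benzyloxy)phenyl]-3-hydroxy-3,4-dihydro-2H-chromen-8-yl]methyl}-2,4-dihydroxy-6-methoxy-5-methylphenyl)ethan-1-one | COc1c(C)c(O)c(Cc2c(OCc3ccccc3)cc(OCc3ccccc3)c3c2O[C@H](c2ccc(OCc4ccccc4)c(OCc4ccccc4)c2)[C@@H](O)C3)c(O)c1C(C)=O | intermediate
19 | pilosanol N, 1-(3-{[(2R,3S)-2-(3,4-dihydroxyphenyl)-3,5,7-trihydroxy-3,4-dihydro-2H-chromen-8-yl]methyl}-2,4-dihydroxy-6-methoxy-5-methylphenyl)ethan-1-one | COc1c(C)c(O)c(Cc2c(O)cc(O)c3c2O[C@H](c2ccc(O)c(O)c2)[C@@H](O)C3)c(O)c1C(C)=O | target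

## Step count and risks

Total step count: 11. Longest linear sequence: 9 steps (steps 1, 2, 3, 4, 6, 7, 9, 10, 11).

Steps most likely to fail:

**1. Step 9 (proposed new method).** Facial discrimination may be eroded because the phenols and the ketone of ring D compete with the methide for the chiral acid. The methide may oligomerise through C6 of ring A. Boron may be lost by ipso-substitution (alkenyl transfer) instead of ring closure.
Fallback with known chemistry, setting out from 5 and coming back at 18: ring C is taken from the chiral pool instead of being made. Commercial (+)-catechin is benzylated at its four phenols (BnBr, K2CO3, DMF) to (2R,3S)-5,7-bis(benzyloxy)-2-[3,4-bis(benzyloxy)phenyl]-3,4-dihydro-2H-chromen-3-ol F1. Compound 5 is aminomethylated at its only free ring carbon with dimethyl(methylidene)ammonium iodide (CH2Cl2, rt) to the Mannich base 1-{3-[(dimethylamino)methyl]-2,4-dihydroxy-6-methoxy-5-methylphenyl}ethan-1-one F2. Heating F1 with F2 in toluene at 100 °C eliminates dimethylamine to the ring D ortho-quinone methide 4-acetyl-3-hydroxy-5-methoxy-6-methyl-2-methylidenecyclohexa-3,5-dien-1-one F3. F3 alkylates C8 of F1, the ring A position that electrophiles prefer in 5,7-di-O-benzyl flavan-3-ols, and gives 18 after separation from any C6 isomer.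

**2. Step 6.** Methide 9 may condense with the electron-rich ring A of 8 or of product 10 instead of with ring D, giving oligomers and over-alkylated material.
Fallback, setting out from 6 and coming back at 10: the same methide is released under neutral to basic conditions, in which 5 reacts as its more nucleophilic phenolate. Compound 6 undergoes a phenol-directed ortho-Mannich reaction with dimethyl(methylidene)ammonium iodide (CH2Cl2, rt) to 3,5-bis(benzyloxy)-2-[(dimethylamino)methyl]phenol F4. Heating F4 with 5 in 1,4-dioxane at 100 °C expels dimethylamine, which first deprotonates 5, and the ammonium phenolate of 5 traps methide 9 at carbon to give 10.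

**3. Step 7.** The boronic acid may be sequestered by the ring D phenols and by the bridged bis-phenol motif, so that the template is not turned over. The released salicyl alcohol may ionise and self-condense during isolation.
Fallback, setting out from 10 and coming back at 12: the carbon is introduced at the aldehyde level and reduced. Magnesium phenolate-directed ortho-formylation of 10 (MgCl2, Et3N, paraformaldehyde, MeCN, reflux) gives 1-{3-[4,6-bis(benzyloxy)-3-formyl-2-hydroxybenzyl]-2,4-dihydroxy-6-methoxy-5-methylphenyl}ethan-1-one F5. Reduction of the aldehyde in F5 with NaBH4 (THF–MeOH, −20 °C), which should be faster than that of the hindered chelated ketone, gives 12.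

Further compounds
F1 | step 9 | (2R,3S)-5,7-bis(benzyloxy)-2-[3,4-bis(benzyloxy)phenyl]-3,4-dihydro-2H-chromen-3-ol | O[C@H]1Cc2c(OCc3ccccc3)cc(OCc3ccccc3)cc2O[C@@H]1c1ccc(OCc2ccccc2)c(OCc2ccccc2)c1
F2 | step 9 | 1-{3-[(dimethylamino)methyl]-2,4-dihydroxy-6-methoxy-5-methylphenyl}ethan-1-one | CC(=O)c1c(O)c(CN(C)C)c(O)c(C)c1OC
F3 | step 9 | 4-acetyl-3-hydroxy-5-methoxy-6-methyl-2-methylidenecyclohexa-3,5-dien-1-one | CC(=O)C1=C(O)C(=C)C(=O)C(C)=C1OC
F4 | step 6 | 3,5-bis(benzyloxy)-2-[(dimethylamino)methyl]phenol | CN(C)Cc1c(O)cc(OCc2ccccc2)cc1OCc1ccccc1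
F5 | step 7 | 1-{3-[4,6-bis(benzyloxy)-3-formyl-2-hydroxybenzyl]-2,4-dihydroxy-6-methoxy-5-methylphenyl}ethan-1-one | CC(=O)c1c(O)c(Cc2c(O)c(C=O)c(OCc3ccccc3)cc2OCc2ccccc2)c(O)c(C)c1OC
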